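The readings are simulated from invented constants; scatter was added.

A small charge of G, 0.010 M, shows a quick fall of G and a slow rise of D: in the midnight run, at 10.0 min, G and D together stand at 24.5% of the charge. The rest is a pool that we cannot see, the charge minus [G] minus [D].

all flasks: G 0.010 M

| run | J | remark | time |
|---|---|---|---|
| dawn | 1.1 equiv | run made earlier |  |
| midnight | 2.3 equiv | run made earlier |  |
| summer | 3.1 equiv | run made earlier |  |
| beta | 1.20 equiv |  | 15 min |
| zeta | 1.50 equiv |  | 15 min |
| epsilon | 2.50 equiv |  | 15 min |
| delta | 4.00 equiv |  | 15 min |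

| run | time / min | D / % | G / % |
|---|---|---|---|
| dawn | 0.833 | 0.6 | 51.7 |
| dawn | 1.50 | 1.0 | 42.0 |
| dawn | 3.00 | 3.1 | 31.6 |
| dawn | 6.00 | 10.3 | 22.6 |
| dawn | 10.0 | 17.6 | 14.9 |
| midnight | 1.00 | 0.7 | 38.9 |
| midnight | 2.50 | 3.3 | 23.8 |
| midnight | 5.00 | 9.7 | 13.3 |
| midnight | 8.00 | 16.0 | 6.4 |
| midnight | 10.0 | 19.9 | 4.6 |
| summer | 1.00 | 1.8 | 33.9 |
| summer | 2.50 | 4.1 | 18.0 |
| summer | 5.00 | 8.8 | 9.0 |
| summer | 8.00 | 17.0 | 3.8 |
| summer | 10.0 | 20.7 | 1.9 |

(standard deviation of a reading: 0.5 percentage points)

- "hardly changes" means that all values lie within two and a half points (for a concentration: within two and a half percent of the largest)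

- amount of D at the end, in percent of the G charged for beta, zeta, epsilon, delta, in this order
- the course of these numbers from the first flask to the last (rises, then falls / hardly changes / rises all the way / falls all the way / falls, then rises)

A bench rule of thumb treats that pool as one intermediate and asks what part of it turns into D each minute, a pseudo-first-order constant. We take the mean rate of D over the last readings of a run and divide it by the mean pool over the same stretch. Dawn gives 0.0271 /min, summer 0.0298 /min. Midnight, with a mean pool of 76.2%, gives 0.0268 /min. Their mean, 0.0279 /min, is our pool constant: D made per minute per unit of pool.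

Does a mean stand in fairly for the curve? Over that midnight stretch the pool moves by 1.5 percentage points between its two ends, so each end lies about 0.984% from the mean. The scatter of the readings weighs more: about 0.00185 /min on the midnight constant, or 6.93% of it, and we can defend no trend with J inside it.

Our own reckoning for epsilon starts from midnight, the nearest run, and gives 30.4%. But the rule stands on charges from 1.1 equiv to 3.1 equiv. Delta's 4.00 equiv is 1.29 times summer's charge, above each charge run so far, so there the constant is untested.

The forecast gives 27.5%, 28.5%, 30% and 30.8%, a row that rises all the way: “I see no sign that extra J hurts D, though the spread is small.” For epsilon our 30.4% stands a little above its 30%.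

The flasks give 25.6%, 27.7%, 29.0% and 25.6%, a row that rises, then falls.

    G + J → L (k = 0.378 /M/s)
    G ⇌ Z (K = 0.720, k = 0.0129 /s)
    J + L ⇌ Q (K = 72.0 /M, k = 2.69 /M/s)
    L ⇌ D (K = 2.30, k = 0.00180 /s)
    G ⇌ X (K = 25.1, k = 0.00147 /s)

Over the stretch from 7.50 min to 15.0 min, the pool constant of zeta comes out at 0.0265 /min, against our 0.0279 /min. Delta gives 0.0193 /min, less than zeta, and at 15.0 min its pool holds Q at 42.1% against 13.1% in zeta. At that moment Q in delta is larger than L, X or Z. The step J + L ⇌ Q is the largest single effect we can show, though not the whole story: with it struck out, delta ends at 53.9% of D instead of 25.6%.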